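## Structural features

- The target is a cyclohex-3-ene (ring atoms C-1 to C-6). C-1 carries a 2,4-dihydroxy-6-methoxybenzoyl group, C-6 a phenyl ring, and the alkene carbon C-4 a 4-methylpent-3-enyl chain; C-2 and C-5 are methylenes.
- C-1 and C-6 are adjacent stereocentres, trans, (1R,6R). C-1 is alpha to the ketone and can be epimerised; C-6 is benzylic, cannot enolise, and must be set absolutely.
- The aryl ketone is di-ortho-substituted, with the acyl carbon between an OH and the OMe and the second OH para. This is a regiochemical problem on a phloroglucinol-type ring.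
- Fragile groups: two trisubstituted alkenes (acid and electrophiles; cation–olefin cyclisation), an electron-rich phenol ring, and the enolisable C-1.
- The connectivity is that of a myrcene/chalcone cycloadduct. The real difficulty is absolute control at C-6 together with the 1,4-relation between the acyl-bearing C-1 and the chain-bearing C-4.
- The key step exploits the array O=C–C-1–C-2–C-3=C-4 inside the ring. It is a gamma,delta-unsaturated carbonyl unit, the retron of a Claisen rearrangement, whose far alkene carbon C-4 is fully substituted.
- Tying the carbonyl oxygen back to C-4 gives a six-membered lactone with a tertiary allylic C–O bond. In that lactone only the future C-6 has to be controlled, and the epimerisable C-1 lets the route converge.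

## Logic of the disconnections

In one sentence: the cyclohexene is made by Ireland–Claisen ring contraction of the 6-vinyl delta-lactone 9.

**21 from 19 (through 20).** Bonds cut: the aryl O–Si bond at the 4-oxygen and the O–CH2 acetal bond at the 2-oxygen. Reason: the two phenols must be masked differently so that the arene can be metalated at one position only. Gain: no skeletal simplification, but phenoxides are kept out of the organolithium and base steps. Demand: fluoride and mild acid that leave two trisubstituted alkenes untouched.

**19 from 18.** Bond cut: C-1–H, re-formed on the other face. Reason: C-1 is the only enolisable stereocentre and trans is the thermodynamic arrangement, so 18 may be any mixture at C-1. Gain: no earlier step has to control C-1. Demand: equilibration that leaves C-6 and the silyl ether alone.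

**18 from 13 and 17 (17 from 16).** Bond cut: aryl C–C(=O). Reason: a di-ortho-substituted aryl ketone is best made by acyl substitution with an aryllithium, and the lithiation site in 16 fixes the oxygenation pattern. Gain: the molecule splits into a carbocyclic acid derivative and a simple arene. Demand: single addition to the amide, and lithiation only between the two coordinating oxygens.

**13 from 12.** Bond cut: amide C–N. Reason: an acyl donor that stops at the ketone. Gain: none in the skeleton. Demand: activation without acid.

**12 from 9 (through 11 and 10), the key disconnection.** Bond cut: ring bond C-1–C-2; the carboxyl oxygen is reconnected to C-4 and the alkene moves from C-3=C-4 to a terminal vinyl group. Reason: the retro-[3,3] shift removes the carbocycle, fixes by constitution where the ring alkene and the chain must appear, and leaves one stereocentre of consequence (C-4 of 9, the future C-6). Gain: ring, alkene regiochemistry and the vicinal pair reduce to one benzylic centre in a lactone whose other centre may be either epimer. Demand: the ketene acetal 10 must rearrange through a boat-like transition state faster than its tertiary allylic C–O bond ionises, and both epimers of 9 must react.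

**9 from 6 and 7 (through 8).** Bonds cut: the lactone acyl C–O bond and the C–C bond between the carbinol carbon and the vinyl group. Reason: a tertiary allylic alcohol next to an ester lactonises by itself. Gain: an acyclic keto ester with one stereocentre. Demand: addition to the ketone in preference to the ester; no facial selectivity is needed.

**6 from 5.** Bond cut: C–CO2Me. Reason: the malonate is the practical acetate donor. Gain: access to the best-developed asymmetric conjugate addition. Demand: dealkoxycarbonylation without retro-Michael.

**5 from 3 and 4.** Bond cut: the benzylic C–C bond to the malonyl carbon. Reason: this is where absolute configuration enters the route, on an unhindered acyclic (E)-enone. Gain: two achiral partners. Demand: high enantiofacial control.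

**3 from 1 and 2.** Bond cut: the C=C bond of the enone. Reason: crossed aldol condensation of two commodity chemicals. Demand: condensation at the methyl, not the methylene, side of 2.

**16 from 15, and 15 from 14.** Bonds cut: O–CH2 and O–Si. Reason: one oxygen must direct lithiation and the other must block it. Demand: mono-silylation of a symmetric diol.

## Other disconnections considered

**Alternative 1: intermolecular Diels–Alder (the first idea).**
- Cut: C-1–C-2 and C-5–C-6.
- Forward step: [4+2] cycloaddition of the protected chalcone A1 with myrcene A2 to give the protected ketone A3.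
- Ground for preferring the chosen plan: one event would have to control the para/meta orientation of a weakly biased 2-alkyl diene, the face of a flexible acyclic enone, and the low reactivity of a twisted chalcone. The activation that reactivity calls for (strong Lewis acid or heat) endangers the trisubstituted alkenes. The chosen plan fixes the regiochemistry by constitution and sets C-6 in a separate, well-understood conjugate addition.

**Alternative 2: conjugate addition, enolate allylation, ring-closing metathesis.**
- Cut: C-3=C-4.
- Forward step: RCM of the diene A4 to A3, with A4 assembled by adding a 2-substituted allyl nucleophile to A1 and trapping the enolate with an allyl halide.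
- Ground for preferring the chosen plan: the two stereocentres would come from two separate events, the first of which (allyl-type conjugate addition to an aryl enone) is prone to 1,2-addition and has no dependable asymmetric version. The metathesis must also choose among three alkenes. The ring contraction closes the ring and places the alkene in a single concerted step.

**Alternative 3: asymmetric conjugate arylation of a cyclohexadienyl ketone.**
- Cut: C-6–phenyl.
- Forward step: rhodium-catalysed addition of a phenylboron reagent to the dienone A5, followed by thermodynamic protonation at C-1, to give A3.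
- Ground for preferring the chosen plan: A5 is a skipped diene one oxidation level below an arene and should aromatise or conjugate under basic rhodium conditions. Its acceptor alkene is trisubstituted and its carbonyl is twisted out of conjugation by the two ortho substituents. Making A5 still needs the regiochemically ambiguous cycloaddition.

Key step: step 5

Assumption 1: locants C-1 to C-6 are those of the cyclohexene ring of the target (C-1 acyl, C-6 phenyl); the target is the trans (1R,6R) isomer.
Assumption 2: the antipode of the step-2 catalyst that delivers (R)-5 is used; both antipodes are accessible, and the sense of induction has not been assigned here.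

## Steps

Step 1
Reactants: 1 benzaldehyde; 2 6-methylhept-5-en-2-one
Product: 3 (E)-7-methyl-1-phenylocta-1,6-dien-3-one
Conditions: NaOH (10% aq.), EtOH, 0 °C to rt
Reagents that add atoms: none
Why: Claisen–Schmidt condensation; under hydroxide the methyl ketone should condense through its CH3 terminus with the non-enolisable aldehyde, and E1cB dehydration to the conjugated (E)-styryl ketone drives the reaction, while the isolated trisubstituted alkene is inert.

Step 2
Reactants: 3 (E)-7-methyl-1-phenylocta-1,6-dien-3-one; 4 dimethyl malonate
Product: 5 dimethyl 2-[(1R)-7-methyl-3-oxo-1-phenyloct-6-en-1-yl]propanedioate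
Conditions: 4 (2 equiv), chiral primary amine–thiourea catalyst derived from trans-cyclohexane-1,2-diamine (10 mol%), PhCO2H (10 mol%), toluene, rt
Reagents that add atoms: none
Why: Organocatalytic asymmetric Michael addition; the primary amine forms an iminium ion with the enone while the thiourea binds the malonate and delivers it to one face of the beta-carbon, which sets the benzylic stereocentre (R). This is the only step in which absolute configuration is created.

Step 3
Reactants: 5 dimethyl 2-[(1R)-7-methyl-3-oxo-1-phenyloct-6-en-1-yl]propanedioate
Product: 6 methyl (3R)-9-methyl-5-oxo-3-phenyldec-8-enoate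
Conditions: LiCl, H2O, DMSO, 140 °C
Reagents that add atoms: none
Why: Krapcho dealkoxycarbonylation; chloride demethylates one ester, the carboxylate loses CO2 and water protonates the enolate. The near-neutral medium should spare the ketone, the alkene and the benzylic centre (no retro-Michael).

Step 4
Reactants: 6 methyl (3R)-9-methyl-5-oxo-3-phenyldec-8-enoate; 7 ethenylmagnesium bromide
Product: 9 (4R,6RS)-6-ethenyl-6-(4-methylpent-3-en-1-yl)-4-phenyloxan-2-one, via bromomagnesium alkoxide 8 (not isolated)
Conditions: 7 (1.3 equiv), LaCl3·2LiCl (0.3 equiv), THF, −78 °C to rt; aq. NH4Cl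
Reagents that add atoms: none
Why: Lanthanum-assisted Grignard 1,2-addition should occur at the ketone in preference to the ester, and the tertiary alkoxide then closes the delta-lactone by 6-exo-trig acyl substitution. The carbinol centre forms without useful induction, and both epimers are wanted because that centre is destroyed in step 5.

Step 5
Reactants: 9 (4R,6RS)-6-ethenyl-6-(4-methylpent-3-en-1-yl)-4-phenyloxan-2-one
Product: 12 (1RS,6R)-4-(4-methylpent-3-en-1-yl)-6-phenylcyclohex-3-ene-1-carboxylic acid, via silyl ketene acetal 10 (not isolated), via trimethylsilyl ester 11 (not isolated)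
Conditions: LDA, THF, −78 °C; TMSCl–Et3N, −78 °C to rt; then toluene, 105 °C; then H2O/MeOH, rt
Reagents that add atoms: none
Why: LDA removes a proton at lactone C-3 (the only acidic site) and O-silylation gives the cyclic ketene acetal 10, in which the C=C–O unit and the 6-vinyl group form the 1,5-diene of an Ireland–Claisen rearrangement. On heating, the [3,3] shift forms the ring bond C-1–C-2 (lactone C-3 to the vinyl terminus) as the tertiary allylic C–O bond breaks, so the lactone contracts to the cyclohex-3-ene and the ring oxygen becomes the silyl carboxylate 11; the closest known reaction type is the Ireland–Claisen ring contraction of alkenyl lactones. The carbocycle closes in a concerted, suprafacial manner through the boat-like, bicyclo[2.2.2]-type transition state that the two-carbon tether enforces, and the alkene can appear only at C-3=C-4 with the chain on C-4, so no regiochemical choice arises. C-6 is the lactone C-4 carbon, a spectator that is carried over unchanged (R). The new centre C-1 is controlled by the face of the ketene acetal that bears the vinyl group: the (4R,6R)-lactone (vinyl cis to phenyl) should give the trans (1R,6R) acid and the (4R,6S)-lactone the cis (1S,6R) acid. The step therefore needs no diastereoselectivity, because the lactone C-6 centre is destroyed and C-1 is corrected in step 10. What it does need is rearrangement faster than ionisation or elimination at the tertiary allylic C–O bond, which the amine-buffered silyl ketene acetal conditions and the early, loose transition state of a tertiary allylic ester are expected to secure.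

Step 6
Reactants: 12 (1RS,6R)-4-(4-methylpent-3-en-1-yl)-6-phenylcyclohex-3-ene-1-carboxylic acid
Product: 13 (1RS,6R)-N-methoxy-N-methyl-4-(4-methylpent-3-en-1-yl)-6-phenylcyclohex-3-ene-1-carboxamide
Conditions: CDI, CH2Cl2, rt; then MeNHOMe·HCl, rt
Reagents that add atoms: N,O-dimethylhydroxylamine hydrochloride, CNOC.Cl
Why: Weinreb amide formation through the acyl imidazolide; the activation is non-acidic and leaves the alkenes alone, and any epimerisation at C-1 is of no consequence at this stage.

Step 7
Reactants: 14 5-methoxybenzene-1,3-diol
Product: 15 3-methoxy-5-{[tri(propan-2-yl)silyl]oxy}phenol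
Conditions: TIPSCl (1.0 equiv), imidazole, DMF, 0 °C to rt
Reagents that add atoms: chlorotri(propan-2-yl)silane (TIPSCl), CC(C)[Si](Cl)(C(C)C)C(C)C
Why: Statistical mono-silylation of a symmetric diol under imidazole catalysis; unreacted diol and bis-silyl ether are separable and recyclable, and the bulky, non-coordinating TIPS group is chosen to shield its two neighbouring ring positions in step 9.

Step 8
Reactants: 15 3-methoxy-5-{[tri(propan-2-yl)silyl]oxy}phenol
Product: 16 [3-methoxy-5-(methoxymethoxy)phenoxy]tri(propan-2-yl)silane
Conditions: MOMCl, i-Pr2NEt, CH2Cl2, 0 °C to rt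
Reagents that add atoms: chloromethyl methyl ether (MOMCl), COCCl
Why: O-alkylation of the remaining phenol to the MOM ether, which serves as a directing group for lithiation and as an acid-labile mask for the future 2-OH.

Step 9
Reactants: 16 [3-methoxy-5-(methoxymethoxy)phenoxy]tri(propan-2-yl)silane; 13 (1RS,6R)-N-methoxy-N-methyl-4-(4-methylpent-3-en-1-yl)-6-phenylcyclohex-3-ene-1-carboxamide
Product: 18 [2-methoxy-6-(methoxymethoxy)-4-{[tri(propan-2-yl)silyl]oxy}phenyl][(1RS,6R)-4-(4-methylpent-3-en-1-yl)-6-phenylcyclohex-3-en-1-yl]methanone, via aryllithium 17 (not isolated)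
Conditions: 16 (2.2 equiv), n-BuLi (2.0 equiv), TMEDA, THF, 0 °C; then 13, −78 °C to 0 °C; aq. NH4Cl
Reagents that add atoms: none
Why: Directed ortho-metalation should remove the ring proton flanked by the two coordinating groups OMe and OMOM, while the positions next to OTIPS are shielded and lack a second director; this fixes the acyl carbon between OMe and the future 2-OH. The aryllithium then adds once to the Weinreb amide because the chelated tetrahedral intermediate survives until the quench.

Step 10
Reactants: 18 [2-methoxy-6-(methoxymethoxy)-4-{[tri(propan-2-yl)silyl]oxy}phenyl][(1RS,6R)-4-(4-methylpent-3-en-1-yl)-6-phenylcyclohex-3-en-1-yl]methanone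
Product: 19 [2-methoxy-6-(methoxymethoxy)-4-{[tri(propan-2-yl)silyl]oxy}phenyl][(1R,6R)-4-(4-methylpent-3-en-1-yl)-6-phenylcyclohex-3-en-1-yl]methanone
Conditions: DBU, dry toluene, 80 °C
Reagents that add atoms: none
Why: Thermodynamic epimerisation through the enol(ate) at C-1; the trans isomer places the aroyl and phenyl groups both pseudo-equatorial on the cyclohexene half-chair and should dominate at equilibrium. C-6 cannot enolise, so its R configuration is untouched, and this step funnels both C-1 epimers (hence both epimers of 9) into (1R,6R).

Step 11
Reactants: 19 [2-methoxy-6-(methoxymethoxy)-4-{[tri(propan-2-yl)silyl]oxy}phenyl][(1R,6R)-4-(4-methylpent-3-en-1-yl)-6-phenylcyclohex-3-en-1-yl]methanone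
Product: 21 (2,4-dihydroxy-6-methoxyphenyl)[(1R,6R)-4-(4-methylpent-3-en-1-yl)-6-phenylcyclohex-3-en-1-yl]methanone, via 4-hydroxy MOM ether 20 (not isolated)
Conditions: TBAF, THF, 0 °C; then 2 M HCl, MeOH, rt
Reagents that add atoms: none
Why: Fluoride cleaves the aryl silyl ether, and dilute methanolic acid then removes the MOM acetal, which is activated by the ortho carbonyl. Acid strength and temperature are kept low so that the trisubstituted alkenes should not be protonated.

## Compound list

1 | benzaldehyde | O=Cc1ccccc1 | starting material
2 | 6-methylhept-5-en-2-one | CC(=O)CCC=C(C)C | starting material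
3 | (E)-7-methyl-1-phenylocta-1,6-dien-3-one | CC(C)=CCCC(=O)/C=C/c1ccccc1 | intermediate
4 | dimethyl propanedioate (dimethyl malonate) | COC(=O)CC(=O)OC | starting material
5 | dimethyl 2-[(1R)-7-methyl-3-oxo-1-phenyloct-6-en-1-yl]propanedioate | COC(=O)C(C(=O)OC)[C@H](c1ccccc1)CC(=O)CCC=C(C)C | intermediate
6 | methyl (3R)-9-methyl-5-oxo-3-phenyldec-8-enoate | COC(=O)C[C@H](c1ccccc1)CC(=O)CCC=C(C)C | intermediate
7 | ethenylmagnesium bromide | C=C[Mg]Br | starting material
8 | bromomagnesium alkoxide of methyl (3R,5RS)-5-ethenyl-5-hydroxy-9-methyl-3-phenyldec-8-enoate | COC(=O)C[C@H](c1ccccc1)CC(C=C)(CCC=C(C)C)O[Mg]Br | intermediate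
9 | (4R,6RS)-6-ethenyl-6-(4-methylpent-3-en-1-yl)-4-phenyloxan-2-one | O=C1C[C@H](c2ccccc2)CC(C=C)(CCC=C(C)C)O1 | intermediate
10 | {[(4R,6RS)-6-ethenyl-6-(4-methylpent-3-en-1-yl)-4-phenyl-5,6-dihydro-4H-pyran-2-yl]oxy}trimethylsilane | C[Si](C)(C)OC1=C[C@H](c2ccccc2)CC(C=C)(CCC=C(C)C)O1 | intermediate
11 | trimethylsilyl (1RS,6R)-4-(4-methylpent-3-en-1-yl)-6-phenylcyclohex-3-ene-1-carboxylate | C[Si](C)(C)OC(=O)C1CC=C(CCC=C(C)C)C[C@H]1c1ccccc1 | intermediate
12 | (1RS,6R)-4-(4-methylpent-3-en-1-yl)-6-phenylcyclohex-3-ene-1-carboxylic acid | OC(=O)C1CC=C(CCC=C(C)C)C[C@H]1c1ccccc1 | intermediate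
13 | (1RS,6R)-N-methoxy-N-methyl-4-(4-methylpent-3-en-1-yl)-6-phenylcyclohex-3-ene-1-carboxamide | CON(C)C(=O)C1CC=C(CCC=C(C)C)C[C@H]1c1ccccc1 | intermediate
14 | 5-methoxybenzene-1,3-diol | COc1cc(O)cc(O)c1 | starting material
15 | 3-methoxy-5-{[tri(propan-2-yl)silyl]oxy}phenol | COc1cc(O)cc(O[Si](C(C)C)(C(C)C)C(C)C)c1 | intermediate
16 | [3-methoxy-5-(methoxymethoxy)phenoxy]tri(propan-2-yl)silane | COCOc1cc(OC)cc(O[Si](C(C)C)(C(C)C)C(C)C)c1 | intermediate
17 | [2-methoxy-6-(methoxymethoxy)-4-{[tri(propan-2-yl)silyl]oxy}phenyl]lithium | [Li]c1c(OC)cc(O[Si](C(C)C)(C(C)C)C(C)C)cc1OCOC | intermediate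
18 | [2-methoxy-6-(methoxymethoxy)-4-{[tri(propan-2-yl)silyl]oxy}phenyl][(1RS,6R)-4-(4-methylpent-3-en-1-yl)-6-phenylcyclohex-3-en-1-yl]methanone | COCOc1cc(O[Si](C(C)C)(C(C)C)C(C)C)cc(OC)c1C(=O)C1CC=C(CCC=C(C)C)C[C@H]1c1ccccc1 | intermediate
19 | [2-methoxy-6-(methoxymethoxy)-4-{[tri(propan-2-yl)silyl]oxy}phenyl][(1R,6R)-4-(4-methylpent-3-en-1-yl)-6-phenylcyclohex-3-en-1-yl]methanone | COCOc1cc(O[Si](C(C)C)(C(C)C)C(C)C)cc(OC)c1C(=O)[C@@H]1CC=C(CCC=C(C)C)C[C@H]1c1ccccc1 | intermediate
20 | [4-hydroxy-2-methoxy-6-(methoxymethoxy)phenyl][(1R,6R)-4-(4-methylpent-3-en-1-yl)-6-phenylcyclohex-3-en-1-yl]methanone | COCOc1cc(O)cc(OC)c1C(=O)[C@@H]1CC=C(CCC=C(C)C)C[C@H]1c1ccccc1 | intermediate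
21 | (2,4-dihydroxy-6-methoxyphenyl)[(1R,6R)-4-(4-methylpent-3-en-1-yl)-6-phenylcyclohex-3-en-1-yl]methanone | COc1cc(O)cc(O)c1C(=O)[C@@H]1CC=C(CCC=C(C)C)C[C@H]1c1ccccc1 | target

## Step count and least certain steps

Total step count: 11. Longest linear sequence: 9 steps (steps 1 to 6, 9, 10, 11); steps 7 and 8 prepare the arene in parallel.

**Step 5 (key step).**
- What may go wrong: ionisation and elimination at the tertiary allylic C–O bond during silylation or heating, or slow rearrangement of the lactone epimer whose phenyl group points towards the ketene acetal bridge, so that material is lost before the ring contracts.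
- Fallback (ring closure by metathesis instead of a sigmatropic shift): it sets out from 6.
  - Wittig methylenation of the ketone (Ph3P=CH2, THF) would give methyl (3R)-9-methyl-5-methylidene-3-phenyldec-8-enoate F1.
  - Deprotonation with LDA and alkylation with allyl bromide would give methyl (3R)-9-methyl-5-methylidene-3-phenyl-2-(prop-2-en-1-yl)dec-8-enoate F2 as C-2 epimers.
  - Ring-closing metathesis (Grubbs II, CH2Cl2, 40 °C) between the allyl and the 1,1-disubstituted alkene would give methyl (1RS,6R)-4-(4-methylpent-3-en-1-yl)-6-phenylcyclohex-3-ene-1-carboxylate F3; the trisubstituted chain alkene is a poor partner.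
  - Saponification (LiOH, THF/H2O) comes back to the route at 12.

**Step 9.**
- What may go wrong: slow addition of the di-ortho-substituted aryllithium to the alpha-branched amide, with competing alpha-deprotonation or N–O cleavage of the amide.
- Fallback (addition to an aldehyde, then oxidation): it sets out from 13.
  - Reduction with DIBAL-H (THF, −78 °C) would give (1RS,6R)-4-(4-methylpent-3-en-1-yl)-6-phenylcyclohex-3-ene-1-carbaldehyde F4, a smaller and more electrophilic acceptor.
  - Addition of 17 would give [2-methoxy-6-(methoxymethoxy)-4-{[tri(propan-2-yl)silyl]oxy}phenyl][(1RS,6R)-4-(4-methylpent-3-en-1-yl)-6-phenylcyclohex-3-en-1-yl]methanol F5.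
  - Dess–Martin oxidation comes back to the route at 18.

**Step 2.**
- What may go wrong: insufficient enantiofacial discrimination or slow turnover of the iminium catalysis with an acyclic enone that carries a long alkyl chain on the ketone side.
- Fallback (auxiliary-controlled azaenolate Michael addition, with the polarity of the bond formation reversed): it sets out from 2.
  - Condensation with SAMP would give (E)-N-[(2S)-2-(methoxymethyl)pyrrolidin-1-yl]-6-methylhept-5-en-2-imine F6.
  - Deprotonation at the methyl terminus with LDA and 1,4-addition to commercial methyl (E)-cinnamate would give methyl (3R)-5-{[(2S)-2-(methoxymethyl)pyrrolidin-1-yl]imino}-9-methyl-3-phenyldec-8-enoate F7. The auxiliary antipode (SAMP or RAMP) is chosen to give 3R; it is written here for SAMP.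
  - Hydrolytic cleavage with aqueous oxalic acid (no ozone, because of the alkene) comes back to the route at 6.

**Step 4.**
- What may go wrong: enolisation of the ketone by the basic vinyl Grignard reagent, competing attack at the ester, or incomplete lactonisation.
- Fallback (alkynylation and semi-hydrogenation): it sets out from 6.
  - Addition of the much less basic ethynylmagnesium bromide and lactonisation would give (4R,6RS)-6-ethynyl-6-(4-methylpent-3-en-1-yl)-4-phenyloxan-2-one F8.
  - Lindlar semi-hydrogenation of the terminal alkyne (H2, Pd/CaCO3/Pb, quinoline) comes back to the route at 9.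

## Further compounds

F1 | step 5 | methyl (3R)-9-methyl-5-methylidene-3-phenyldec-8-enoate | COC(=O)C[C@H](c1ccccc1)CC(=C)CCC=C(C)C
F2 | step 5 | methyl (2RS,3R)-9-methyl-5-methylidene-3-phenyl-2-(prop-2-en-1-yl)dec-8-enoate | COC(=O)C(CC=C)[C@H](c1ccccc1)CC(=C)CCC=C(C)C
F3 | step 5 | methyl (1RS,6R)-4-(4-methylpent-3-en-1-yl)-6-phenylcyclohex-3-ene-1-carboxylate | COC(=O)C1CC=C(CCC=C(C)C)C[C@H]1c1ccccc1
F4 | step 9 | (1RS,6R)-4-(4-methylpent-3-en-1-yl)-6-phenylcyclohex-3-ene-1-carbaldehyde | O=CC1CC=C(CCC=C(C)C)C[C@H]1c1ccccc1
F5 | step 9 | [2-methoxy-6-(methoxymethoxy)-4-{[tri(propan-2-yl)silyl]oxy}phenyl][(1RS,6R)-4-(4-methylpent-3-en-1-yl)-6-phenylcyclohex-3-en-1-yl]methanol | COCOc1cc(O[Si](C(C)C)(C(C)C)C(C)C)cc(OC)c1C(O)C1CC=C(CCC=C(C)C)C[C@H]1c1ccccc1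
F6 | step 2 | (E)-N-[(2S)-2-(methoxymethyl)pyrrolidin-1-yl]-6-methylhept-5-en-2-imine | COC[C@@H]1CCCN1/N=C(\C)CCC=C(C)C
F7 | step 2 | methyl (3R)-5-{[(2S)-2-(methoxymethyl)pyrrolidin-1-yl]imino}-9-methyl-3-phenyldec-8-enoate | COC(=O)C[C@H](c1ccccc1)CC(CCC=C(C)C)=NN1CCC[C@H]1COC
F8 | step 4 | (4R,6RS)-6-ethynyl-6-(4-methylpent-3-en-1-yl)-4-phenyloxan-2-one | O=C1C[C@H](c2ccccc2)CC(C#C)(CCC=C(C)C)O1
A1 | alternative 1 | (E)-1-[2-methoxy-4,6-bis(methoxymethoxy)phenyl]-3-phenylprop-2-en-1-one | COCOc1cc(OC)c(C(=O)/C=C/c2ccccc2)c(OCOC)c1
A2 | alternative 1 | myrcene (7-methyl-3-methylideneocta-1,6-diene) | C=CC(=C)CCC=C(C)C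
A3 | alternative 1 | [2-methoxy-4,6-bis(methoxymethoxy)phenyl][(1R,6R)-4-(4-methylpent-3-en-1-yl)-6-phenylcyclohex-3-en-1-yl]methanone | COCOc1cc(OC)c(C(=O)[C@@H]2CC=C(CCC=C(C)C)C[C@H]2c2ccccc2)c(OCOC)c1
A4 | alternative 2 | (2R,3R)-1-[2-methoxy-4,6-bis(methoxymethoxy)phenyl]-9-methyl-5-methylidene-3-phenyl-2-(prop-2-en-1-yl)dec-8-en-1-one | COCOc1cc(OC)c(C(=O)[C@H](CC=C)[C@H](c2ccccc2)CC(=C)CCC=C(C)C)c(OCOC)c1
A5 | alternative 3 | [2-methoxy-4,6-bis(methoxymethoxy)phenyl][4-(4-methylpent-3-en-1-yl)cyclohexa-1,4-dien-1-yl]methanone | COCOc1cc(OC)c(C(=O)C2=CCC(CCC=C(C)C)=CC2)c(OCOC)c1
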